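**Retrosynthetic overview**

1. The 1,3-diketone is cut between its CH2 and the ring-A carbonyl: a crossed Claisen condensation joins 6-acetyl-7-hydroxy-2,2-dimethyl-2H-chromene to a TIPS-protected methyl 4-hydroxy-3-prenylbenzoate, and fluoride removes the silyl group last.
2. The acetyl group of the chromene half comes from a C6 bromide (Br/Li exchange, Weinreb acetylation).
3. Key disconnection: the pyran ring is opened at O1–C2 and C3=C4 together, giving 5-bromo-2,4-dihydroxybenzaldehyde and (2-methylprop-1-enyl)boronic acid; forward, an amine-catalysed Petasis alkenylation / amine loss / oxa-6π electrocyclisation cascade.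
4. Enabling feature: O1 (on C8a) and C4 (on C4a) sit on adjacent carbons of ring B, a salicylaldehyde retron, and the gem-dimethyl C2 with C3 maps onto an isobutenyl nucleophile. The formyl group has only one ortho hydroxyl, so the linear 6,7-fusion is fixed by construction (direct chromenylation of 4-acylresorcinols tends to close at the carbon between the two oxygens instead).
5. Ring A: the prenyl C–C bond comes from methyl 4-hydroxy-3-iodobenzoate (I/Mg exchange, Cu-catalysed SN2 prenylation). Both benzene rings are bought; the pyran ring is the only ring formed, and it is formed first.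

Key step: step 1

Remark on the chemistry: the target has no stereogenic centre and no stereogenic double bond (the ring alkene is necessarily cis, the prenyl alkene carries two methyls), so the "single enantiomer" needs no stereocontrol. The 1,3-diketones are drawn as diketo forms although the chelated enol should dominate. Partners whose carbon atoms remain in the target are numbered as reactants; other atom-donating reagents stand on the reagent line. Compounds 1, 2, 6, 10 and 12 are catalogue chemicals.

**Route**

Step 1
Reactants: 1 5-bromo-2,4-dihydroxybenzaldehyde; 2 (2-methylprop-1-en-1-yl)boronic acid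
Product: 5 6-bromo-2,2-dimethyl-2H-chromen-7-ol, via racemic 4-bromo-6-[1-(dibenzylamino)-3-methylbut-2-en-1-yl]benzene-1,3-diol 3 (not isolated), via ortho-quinone methide 4-bromo-3-hydroxy-6-(3-methylbut-2-en-1-ylidene)cyclohexa-2,4-dien-1-one 4 (not isolated)
Conditions: 2 (1.5 equiv), Bn2NH (0.3 equiv), 1,4-dioxane, 90 °C
Reagents that add atoms: none
Why: The aldehyde of 1 condenses with Bn2NH to an iminium ion while the ortho phenol binds 2 as a tetracoordinate boronate, which hands its 2-methylprop-1-enyl group to the iminium carbon (Petasis borono-Mannich step, new C4–C3 bond) to give allylic amine 3; at 90 °C 3 expels Bn2NH, pushed by the ortho and para oxygens, to give ortho-quinone methide 4 (C3=C4 in place), and 4 closes by oxa-6π electrocyclisation (new O1–C2 bond), which restores aromaticity and returns the amine for turnover. The closest known reaction type is the amine-catalysed Petasis condensation of salicylaldehydes with alkenylboronic acids to 2H-chromenes. The pyran ring closes by a thermal disrotatory 6π electrocyclisation of the 1-oxatriene, a formal 6-endo O–C closure that the gem-dimethyl terminus favours. No stereocentre results, because C2 carries two methyl groups and the amine-bearing carbon of racemic 3 becomes sp2. The selectivity needed is regiochemical (linear versus angular fusion, one phenol oxygen versus the other), and it is secured because the formyl group of 1 has a hydroxyl on only one neighbouring carbon, so alkenyl delivery and ring closure can use only that oxygen, while the para hydroxyl and the C–Br bond are spectators; the slower iminium chemistry expected from the para hydroxyl is met with excess 2 and prolonged heating.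

Step 2
Reactants: 5 6-bromo-2,2-dimethyl-2H-chromen-7-ol; 6 N-methoxy-N-methylacetamide
Product: 9 1-(7-hydroxy-2,2-dimethyl-2H-chromen-6-yl)ethan-1-one, via lithium 6-lithio-2,2-dimethyl-2H-chromen-7-olate 7 (not isolated), via dilithium tetrahedral adduct lithium 6-{1-(lithiooxy)-1-[methoxy(methyl)amino]ethyl}-2,2-dimethyl-2H-chromen-7-olate 8 (not isolated)
Conditions: n-BuLi (2.2 equiv), THF, −78 → −20 °C; then 6 (1.5 equiv), −78 °C → rt; aq NH4Cl
Reagents that add atoms: none
Why: The first equivalent of n-BuLi forms the phenoxide and the second performs bromine–lithium exchange to the ortho-lithiophenoxide 7, which adds once to the Weinreb amide to give chelate 8 that collapses to the methyl ketone only on work-up (Weinreb ketone synthesis); the chromene has no acidic C–H to interfere.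

Step 3
Reactants: 10 methyl 4-hydroxy-3-iodobenzoate
Product: 11 methyl 3-iodo-4-[(triisopropylsilyl)oxy]benzoate
Conditions: TIPSCl (1.2 equiv), imidazole (2.5 equiv), DMF, rt
Reagents that add atoms: triisopropylsilyl chloride, CC(C)[Si](Cl)(C(C)C)C(C)C
Why: Standard imidazole-promoted silylation of an acidic phenol; TIPS is chosen because it should survive the organomagnesium and alkoxide-base steps and is removed by fluoride without acid, which the chromene, the ortho-prenylphenol and the 2'-hydroxy-1,3-diketone would not tolerate.

Step 4
Reactants: 11 methyl 3-iodo-4-[(triisopropylsilyl)oxy]benzoate; 12 1-bromo-3-methylbut-2-ene (prenyl bromide)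
Product: 14 methyl 3-(3-methylbut-2-en-1-yl)-4-[(triisopropylsilyl)oxy]benzoate, via {5-(methoxycarbonyl)-2-[(triisopropylsilyl)oxy]phenyl}magnesium chloride 13 (not isolated)
Conditions: i-PrMgCl·LiCl (1.1 equiv), THF, −40 °C; then CuBr·SMe2 (10 mol %), 12 (1.5 equiv), −40 → 0 °C
Reagents that add atoms: none
Why: Iodine–magnesium exchange with the turbo-Grignard reagent is faster than attack on the methyl ester at −40 °C, and copper-catalysed allylic substitution of arylmagnesium 13 on prenyl bromide should occur at the unsubstituted α-carbon (SN2 mode), because γ-attack would build a quaternary benzylic carbon beside the bulky ortho silyloxy group.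

Step 5
Reactants: 9 1-(7-hydroxy-2,2-dimethyl-2H-chromen-6-yl)ethan-1-one; 14 methyl 3-(3-methylbut-2-en-1-yl)-4-[(triisopropylsilyl)oxy]benzoate
Product: 16 1-(7-hydroxy-2,2-dimethyl-2H-chromen-6-yl)-3-{3-(3-methylbut-2-en-1-yl)-4-[(triisopropylsilyl)oxy]phenyl}propane-1,3-dione, via dipotassium 6-(1-oxidoethenyl)-2,2-dimethyl-2H-chromen-7-olate 15 (not isolated)
Conditions: KOt-Bu (3.5 equiv), 14 (1.2 equiv), THF, 0 °C → rt (50 °C if needed); aq NH4Cl
Reagents that add atoms: none
Why: Crossed Claisen condensation: tert-butoxide forms the phenoxide and, reversibly, the enolate (dianion 15), whose carbon acylates on the non-enolisable ester 14, and irreversible deprotonation of the product 1,3-diketone drives the equilibrium; the hindered base should leave the aryl TIPS ether and both alkenes untouched.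

Step 6
Reactants: 16 1-(7-hydroxy-2,2-dimethyl-2H-chromen-6-yl)-3-{3-(3-methylbut-2-en-1-yl)-4-[(triisopropylsilyl)oxy]phenyl}propane-1,3-dione
Product: 17 Glyinflanin C, 1-(7-hydroxy-2,2-dimethyl-2H-chromen-6-yl)-3-[4-hydroxy-3-(3-methylbut-2-en-1-yl)phenyl]propane-1,3-dione
Conditions: TBAF (1.2 equiv), THF, 0 °C; aq NH4Cl
Reagents that add atoms: none
Why: Fluoride cleaves the aryl Si–O bond (silyl ether deprotection) under non-acidic conditions, so flavone formation from the 2'-hydroxy-1,3-diketone, cyclisation of the ortho-prenylphenol and hydration of the chromene are avoided.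

**Compound list**

1 | 5-bromo-2,4-dihydroxybenzaldehyde | O=Cc1cc(Br)c(O)cc1O | starting material
2 | (2-methylprop-1-en-1-yl)boronic acid | CC(C)=CB(O)O | starting material
3 | 4-bromo-6-[1-(dibenzylamino)-3-methylbut-2-en-1-yl]benzene-1,3-diol (racemic, not isolated) | CC(C)=CC(N(Cc1ccccc1)Cc1ccccc1)c1cc(Br)c(O)cc1O | intermediate
4 | 4-bromo-3-hydroxy-6-(3-methylbut-2-en-1-ylidene)cyclohexa-2,4-dien-1-one (ortho-quinone methide, not isolated) | CC(C)=CC=C1C=C(Br)C(O)=CC1=O | intermediate
5 | 6-bromo-2,2-dimethyl-2H-chromen-7-ol | CC1(C)C=Cc2cc(Br)c(O)cc2O1 | intermediate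
6 | N-methoxy-N-methylacetamide | CC(=O)N(C)OC | starting material
7 | lithium 6-lithio-2,2-dimethyl-2H-chromen-7-olate (not isolated) | CC1(C)C=Cc2cc([Li])c(O[Li])cc2O1 | intermediate
8 | lithium 6-{1-(lithiooxy)-1-[methoxy(methyl)amino]ethyl}-2,2-dimethyl-2H-chromen-7-olate (not isolated) | CC(O[Li])(N(C)OC)c1cc2C=CC(C)(C)Oc2cc1O[Li] | intermediate
9 | 1-(7-hydroxy-2,2-dimethyl-2H-chromen-6-yl)ethan-1-one | CC(=O)c1cc2C=CC(C)(C)Oc2cc1O | intermediate
10 | methyl 4-hydroxy-3-iodobenzoate | COC(=O)c1ccc(O)c(I)c1 | starting material
11 | methyl 3-iodo-4-[(triisopropylsilyl)oxy]benzoate | COC(=O)c1ccc(O[Si](C(C)C)(C(C)C)C(C)C)c(I)c1 | intermediate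
12 | 1-bromo-3-methylbut-2-ene | CC(C)=CCBr | starting material
13 | {5-(methoxycarbonyl)-2-[(triisopropylsilyl)oxy]phenyl}magnesium chloride (not isolated) | COC(=O)c1ccc(O[Si](C(C)C)(C(C)C)C(C)C)c([Mg]Cl)c1 | intermediate
14 | methyl 3-(3-methylbut-2-en-1-yl)-4-[(triisopropylsilyl)oxy]benzoate | COC(=O)c1ccc(O[Si](C(C)C)(C(C)C)C(C)C)c(CC=C(C)C)c1 | intermediate
15 | dipotassium 6-(1-oxidoethenyl)-2,2-dimethyl-2H-chromen-7-olate (not isolated) | C=C([O-])c1cc2C=CC(C)(C)Oc2cc1[O-].[K+].[K+] | intermediate
16 | 1-(7-hydroxy-2,2-dimethyl-2H-chromen-6-yl)-3-{3-(3-methylbut-2-en-1-yl)-4-[(triisopropylsilyl)oxy]phenyl}propane-1,3-dione | CC(C)=CCc1cc(C(=O)CC(=O)c2cc3C=CC(C)(C)Oc3cc2O)ccc1O[Si](C(C)C)(C(C)C)C(C)C | intermediate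
17 | Glyinflanin C | CC(C)=CCc1cc(C(=O)CC(=O)c2cc3c(cc2O)OC(C)(C)C=C3)ccc1O | target

**Step count and risks**

Total steps: 6. Longest linear sequence: 4 steps (1 → 5 → 9 → 16 → 17, or 10 → 11 → 14 → 16 → 17).

Steps most likely to fail:

Step 1 (key step). The alkenyl transfer may stall because the para hydroxyl, partly present as its ammonium phenoxide, lowers the electrophilicity of the iminium ion, and the alkenylboronic acid may be lost by protodeboronation before it is transferred. Fallback, from 1 back to 5: the catalytic cascade is replaced by a stoichiometric organomagnesium addition and a separate dehydrative ring closure. Compound 1 is treated with 2-methylprop-1-en-1-ylmagnesium bromide (3.5 equiv, THF, 0 °C → rt; two equivalents are used up by the phenols) to give racemic 4-bromo-6-(1-hydroxy-3-methylbut-2-en-1-yl)benzene-1,3-diol F1. Warming F1 in toluene with catalytic PPTS should eliminate water to the same ortho-quinone methide 4, which electrocyclises to 5.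

Step 5. Intermolecular acylation of the enolate by the electron-rich ester may be slow, and the methoxide released may strip the silyl group from unreacted ester, turning it into an unreactive phenoxide. Fallback, from 14 and 9 back to 16: the acyl transfer is made intramolecular. The methyl ester of 14 is cleaved with Me3SnOH (1,2-dichloroethane, 80 °C), which should spare the aryl silyl ether, to give 3-(3-methylbut-2-en-1-yl)-4-[(triisopropylsilyl)oxy]benzoic acid F2. F2 is esterified with the phenol of 9 (EDC·HCl, DMAP, CH2Cl2) to give 6-acetyl-2,2-dimethyl-2H-chromen-7-yl 3-(3-methylbut-2-en-1-yl)-4-[(triisopropylsilyl)oxy]benzoate F3. F3 is rearranged with KOt-Bu in THF at 0 °C (Baker–Venkataraman O→C acyl migration) to 16.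

Step 4. Competing γ-attack (SN2′) would give the reverse-prenyl isomer, and the arylmagnesium may add to the ester before the allylation is complete. Fallback, from 11 back to 14: the polarity of the coupling is changed. Miyaura borylation of 11 (B2pin2, Pd(dppf)Cl2, KOAc, dioxane, 80 °C) gives methyl 3-(4,4,5,5-tetramethyl-1,3,2-dioxaborolan-2-yl)-4-[(triisopropylsilyl)oxy]benzoate F4. F4 is coupled with prenyl bromide 12 under Pd(0) catalysis (Pd(PPh3)4, K2CO3, toluene/H2O, 50 °C); reductive elimination from the aryl(π-prenyl)palladium species should place the aryl group on the unsubstituted allyl terminus and give 14.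

**Further compounds**

F1 | step 1 | 4-bromo-6-(1-hydroxy-3-methylbut-2-en-1-yl)benzene-1,3-diol (racemic) | CC(C)=CC(O)c1cc(Br)c(O)cc1O
F2 | step 5 | 3-(3-methylbut-2-en-1-yl)-4-[(triisopropylsilyl)oxy]benzoic acid | OC(=O)c1ccc(O[Si](C(C)C)(C(C)C)C(C)C)c(CC=C(C)C)c1
F3 | step 5 | 6-acetyl-2,2-dimethyl-2H-chromen-7-yl 3-(3-methylbut-2-en-1-yl)-4-[(triisopropylsilyl)oxy]benzoate | CC(=O)c1cc2C=CC(C)(C)Oc2cc1OC(=O)c1ccc(O[Si](C(C)C)(C(C)C)C(C)C)c(CC=C(C)C)c1
F4 | step 4 | methyl 3-(4,4,5,5-tetramethyl-1,3,2-dioxaborolan-2-yl)-4-[(triisopropylsilyl)oxy]benzoate | COC(=O)c1ccc(O[Si](C(C)C)(C(C)C)C(C)C)c(B2OC(C)(C)C(C)(C)O2)c1
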